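**Retrosynthetic overview**
1. Target ⇒ remove two aryl acetates and add H2 across one C=C (stereochemistry relayed from the neighbouring centre) ⇒ (E)-benzylidene succinic half-ester.
2. Key disconnection is the methyl ester C–O bond ⇒ MeOH plus a racemic, configurationally labile 3-aryl-4-benzylidene succinic anhydride. A catalytic dynamic kinetic methanolysis fixes both the regiochemistry and the first stereocentre.
3. Exocyclic C=C ⇒ Wittig reaction of an arylmaleic anhydride/PPh3 ylide with a prenylated benzaldehyde.
4. Arylmaleic anhydride ⇒ Perkin condensation of 4-hydroxyphenylacetic acid with glyoxylic acid. The aldehyde ⇒ ortho C-prenylation of 4-hydroxybenzaldehyde.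
5. Rings: both benzene rings are bought. The only ring made is the five-membered anhydride (step 2), which is opened on purpose in the key step.

**Assumption:** operations run in one flask without isolation count as one step, and the sense of induction of (DHQ)2AQN is assigned by analogy with related alcoholytic resolutions, so (DHQD)2AQN replaces it if the sense proves opposite.

**Step 1**
Reactants: 1 4-hydroxybenzaldehyde; 2 prenyl bromide (1-bromo-3-methylbut-2-ene)
Product: 4 4-formyl-2-(3-methylbut-2-enyl)phenyl acetate, via 4-hydroxy-3-prenylbenzaldehyde 3 (not isolated)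
Conditions: KOH, H2O, 25 °C, 24 h; then KOH, Ac2O, 0 °C, 30 min
Reagents that add atoms: acetic anhydride CC(=O)OC(C)=O
Why: Ambident phenoxide alkylation in water, where the hydrogen-bonded oxygen is masked so the ortho carbon (para is blocked) attacks the allylic bromide by SN2 and rearomatises, followed by Schotten–Baumann acetylation of the same phenoxide; no stereocentre is formed.

**Step 2**
Reactants: 5 4-hydroxyphenylacetic acid; 6 glyoxylic acid (monohydrate)
Product: 7 3-(4-acetoxyphenyl)furan-2,5-dione
Conditions: Ac2O, Et3N, 90 °C, 4 h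
Reagents that add atoms: acetic anhydride CC(=O)OC(C)=O
Why: Perkin–Oglialoro condensation, in which the mixed anhydride of the arylacetic acid enolises, adds to the aldehyde carbon and dehydrates, the cis-diacid closes to the cyclic anhydride in hot Ac2O, and the phenol is acetylated in the same pot; no stereocentre is formed.

**Step 3**
Reactants: 7 3-(4-acetoxyphenyl)furan-2,5-dione; 4 4-formyl-2-(3-methylbut-2-enyl)phenyl acetate
Product: 9 rac-(E)-3-(4-acetoxyphenyl)-4-[4-acetoxy-3-(3-methylbut-2-enyl)benzylidene]dihydrofuran-2,5-dione, via phosphonium ylide 8 (not isolated)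
Conditions: PPh3, toluene, 25 °C, 1 h; then 4, PhCO2H (10 mol %), 60 °C
Reagents that add atoms: none
Why: Phospha-Michael addition of PPh3 to the unsubstituted alkene carbon and a proton shift give the carbonyl-stabilised cyclic ylide, whose Wittig olefination with the aromatic aldehyde gives the (E)-alkene (aryl anti to the ring C=O) as usual for stabilised ylides; C3 is formed racemic, which is what step 4 needs.

**Step 4 (key step)**
Reactants: 9 rac-(E)-3-(4-acetoxyphenyl)-4-[4-acetoxy-3-(3-methylbut-2-enyl)benzylidene]dihydrofuran-2,5-dione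
Product: 10 (2E,3R)-3-(4-acetoxyphenyl)-2-[4-acetoxy-3-(3-methylbut-2-enyl)benzylidene]-4-methoxy-4-oxobutanoic acid
Conditions: (DHQ)2AQN (15 mol %), MeOH (3 equiv), MTBE, −20 °C, 48 h
Reagents that add atoms: methanol CO
Why: Proposed new method: dynamic kinetic resolution by alcoholysis of a labile α-aryl-α'-alkylidene succinic anhydride, in which the quinuclidine nitrogen reversibly removes C3–H of 9 (α-carbonyl, benzylic and allylic, giving an achiral 2-oxidofuran dienolate) so the enantiomers interconvert, while the same catalyst delivers MeOH by general-base catalysis to the non-conjugated C=O next to C3 of one enantiomer only (the cinnamoyl-type C=O is deactivated, as in itaconic and benzylidenesuccinic anhydride alcoholysis), so one event forms the ester C–O bond, fixes the regiochemistry and freezes the stereocentre because the acyclic ester/carboxylate is far less acidic; the closest known reaction types are cinchona-catalysed desymmetrisation and parallel kinetic resolution of succinic anhydrides and the alcoholytic DKR of 5-aryl-1,3-dioxolane-2,4-diones.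

**Step 5**
Reactants: 10 (2E,3R)-3-(4-acetoxyphenyl)-2-[4-acetoxy-3-(3-methylbut-2-enyl)benzylidene]-4-methoxy-4-oxobutanoic acid
Product: 12 asperteretal G2 = (2S,3S)-2-[4-hydroxy-3-(3-methylbut-2-enyl)benzyl]-3-(4-hydroxyphenyl)-4-methoxy-4-oxobutanoic acid, via bis-acetate 11 (not isolated)
Conditions: [Rh(cod)((R,R)-Et-DuPhos)]BF4 (2 mol %), H2 (10 bar), MeOH, 25 °C; then NH3 (7 M in MeOH), 0 °C, 1 h; citric acid work-up
Reagents that add atoms: none
Why: Chelation-controlled Rh(I) asymmetric hydrogenation of an itaconate-type half-ester, where alkene/carbonyl chelation makes this C=C react far faster than the isolated trisubstituted prenyl alkene, A(1,3) strain places C3–H in the alkene plane so H2 arrives anti to the aryl group on the face the (R,R)-ligand also prefers (matched) and sets (2S), and mild aminolysis of the aryl acetates then leaves the methyl ester and both stereocentres untouched.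

**Compound list**
1 | 4-hydroxybenzaldehyde | O=Cc1ccc(O)cc1 | starting material
2 | prenyl bromide (1-bromo-3-methylbut-2-ene) | CC(C)=CCBr | starting material
3 | 4-hydroxy-3-(3-methylbut-2-enyl)benzaldehyde | O=Cc1ccc(O)c(CC=C(C)C)c1 | intermediate
4 | 4-formyl-2-(3-methylbut-2-enyl)phenyl acetate | O=Cc1ccc(OC(C)=O)c(CC=C(C)C)c1 | intermediate
5 | 4-hydroxyphenylacetic acid | OC(=O)Cc1ccc(O)cc1 | starting material
6 | glyoxylic acid (used as the monohydrate) | O=CC(=O)O | starting material
7 | 3-(4-acetoxyphenyl)furan-2,5-dione (arylmaleic anhydride) | CC(=O)Oc1ccc(cc1)C1=CC(=O)OC1=O | intermediate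
8 | rac-3-(4-acetoxyphenyl)-4-(triphenylphosphoranylidene)dihydrofuran-2,5-dione (ylide) | CC(=O)Oc1ccc(cc1)C1C(=O)OC(=O)C1=P(c1ccccc1)(c1ccccc1)c1ccccc1 | intermediate
9 | rac-(E)-3-(4-acetoxyphenyl)-4-[4-acetoxy-3-(3-methylbut-2-enyl)benzylidene]dihydrofuran-2,5-dione (benzylidene aryl trans to the adjacent ring C=O) | CC(=O)Oc1ccc(cc1)C1C(=O)OC(=O)/C1=C/c1ccc(OC(C)=O)c(CC=C(C)C)c1 | intermediate
10 | (2E,3R)-3-(4-acetoxyphenyl)-2-[4-acetoxy-3-(3-methylbut-2-enyl)benzylidene]-4-methoxy-4-oxobutanoic acid (same spatial arrangement at C3 as in the target; the label is R only because the sp2 carbon outranks the aryl group) | COC(=O)[C@H](c1ccc(OC(C)=O)cc1)/C(C(=O)O)=C\c1ccc(OC(C)=O)c(CC=C(C)C)c1 | intermediate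
11 | (2S,3S)-3-(4-acetoxyphenyl)-2-[4-acetoxy-3-(3-methylbut-2-enyl)benzyl]-4-methoxy-4-oxobutanoic acid | COC(=O)[C@H](c1ccc(OC(C)=O)cc1)[C@H](Cc1ccc(OC(C)=O)c(CC=C(C)C)c1)C(=O)O | intermediate
12 | asperteretal G2, (2S,3S)-2-[4-hydroxy-3-(3-methylbut-2-enyl)benzyl]-3-(4-hydroxyphenyl)-4-methoxy-4-oxobutanoic acid | COC(=O)[C@H](c1ccc(O)cc1)[C@H](Cc1ccc(O)c(CC=C(C)C)c1)C(=O)O | target

**Total step count:** 5.
**Longest linear sequence:** 4 (step 1 or step 2, then 3, 4, 5).

**Three steps most likely to fail**

**Step 4 (the new step).**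
- Racemisation may be slower than methanolysis, which would leave a plain kinetic resolution capped at 50 %.
- The dienolate may be reprotonated at the benzylidene carbon, so the C=C drifts into the ring.
- MeOH may give only moderate ee.

The fallback uses known chemistry, sets out from 9 and returns at 10. Uncatalysed methanolysis (MeOH, 40 °C) follows the same innate regioselectivity and gives the racemic half-ester F1. Crystallisation from EtOAc with 1-phenylethylamine of the appropriate handedness gives the less soluble diastereomeric ammonium salt F2; the amine enantiomer is chosen by testing which salt crystallises. Cold dilute acid liberates 10. The mother liquor is racemised with catalytic DBU and recycled.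

**Step 3.** Ylide 8 is hindered by the neighbouring aryl-bearing carbon, and product 9 is base-sensitive. The fallback sets out from 7 (and 4) and returns at 9. It carries out the olefination on an acyclic diester and closes the ring last.
- MeOH with catalytic H2SO4 converts 7 into dimethyl (Z)-2-(4-hydroxyphenyl)but-2-enedioate F3.
- The known tributylphosphine-mediated olefination of maleates with aldehydes (PBu3, 4, toluene, 80 °C) gives the racemic benzylidene succinate diester F4.
- LiOH in aqueous THF gives the diacid bisphenol F5.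
- Ac2O with catalytic pyridine at 40 °C re-acetylates both phenols and closes the anhydride to 9.

**Step 2.** Glyoxylic acid is an unusual Perkin partner. It can oligomerise, and Dakin–West acetylation of the arylacetic acid can compete. The fallback sets out from 6 and returns at 7.
- Knoevenagel-type condensation of 6 with commercial 4-hydroxyphenylacetonitrile (K2CO3, MeOH) gives potassium (Z)-3-cyano-3-(4-hydroxyphenyl)acrylate F6.
- HCO2H/H2SO4 at reflux hydrolyses the nitrile and closes the ring to 3-(4-hydroxyphenyl)furan-2,5-dione F7.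
- Ac2O acetylates the phenol to give 7.

**Further compounds**
F1 | step 4 | rac-(E)-3-(4-acetoxyphenyl)-2-[4-acetoxy-3-(3-methylbut-2-enyl)benzylidene]-4-methoxy-4-oxobutanoic acid | COC(=O)C(c1ccc(OC(C)=O)cc1)/C(C(=O)O)=C\c1ccc(OC(C)=O)c(CC=C(C)C)c1
F2 | step 4 | 1-phenylethylammonium salt of 10 (one amine enantiomer, its stereocentre left unspecified in the SMILES) | COC(=O)[C@H](c1ccc(OC(C)=O)cc1)/C(C(=O)[O-])=C\c1ccc(OC(C)=O)c(CC=C(C)C)c1.CC([NH3+])c1ccccc1
F3 | step 3 | dimethyl (Z)-2-(4-hydroxyphenyl)but-2-enedioate | COC(=O)/C=C(\C(=O)OC)c1ccc(O)cc1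
F4 | step 3 | dimethyl rac-(E)-2-[4-acetoxy-3-(3-methylbut-2-enyl)benzylidene]-3-(4-hydroxyphenyl)succinate | COC(=O)C(c1ccc(O)cc1)/C(C(=O)OC)=C\c1ccc(OC(C)=O)c(CC=C(C)C)c1
F5 | step 3 | rac-(E)-2-[4-hydroxy-3-(3-methylbut-2-enyl)benzylidene]-3-(4-hydroxyphenyl)succinic acid | OC(=O)C(c1ccc(O)cc1)/C(C(=O)O)=C\c1ccc(O)c(CC=C(C)C)c1
F6 | step 2 | potassium (Z)-3-cyano-3-(4-hydroxyphenyl)acrylate | N#C/C(c1ccc(O)cc1)=C\C(=O)[O-].[K+]
F7 | step 2 | 3-(4-hydroxyphenyl)furan-2,5-dione | O=C1OC(=O)C(c2ccc(O)cc2)=C1
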